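Its constants belong to no real substance; what happens was integrated by code.

I began from the amounts: each D takes on G one at a time, so every rung of the ladder up to G.Z costs one G, and the first thing I asked was how many G spring charged per D.

| setting | spring | noon |
|---|---|---|
| D | 0.10 M | 0.10 M |
| G | 0.250 M | 0.750 M |
| time | 15 min | 15 min |

    D + G → D.G (k1 = 0.070 L mol⁻¹ s⁻¹)
    G + D.G → G.D.G (k2 = 0.18 L mol⁻¹ s⁻¹)
    G + G.D.G → Z (k3 = 0.21 L mol⁻¹ s⁻¹)
    G + Z → G.Z (k4 = 0.017 L mol⁻¹ s⁻¹)
    D + G.Z → D.G.Z (k5 = 0.23 L mol⁻¹ s⁻¹)

- which of these there is most of at the end, counted by the D in it, spring (D.G / D.G.Z / Z / G.D.G / G.Z)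
- which of these there is most of at the end, counted by the D in it, noon (D.G / D.G.Z / Z / G.D.G / G.Z)
- final amount of the leader among these, as a percentage of the D charged, in spring
- final amount of the leader among these, as a percentage of the D charged, in noon

- in percentages every species weighs as the D in it: one D.G.Z counts as two
- run time (spring): 15 min

Standing at Z costs 3 G per D, and spring charged 2.50, so in spring G was the limiting reagent and Z could hold at most 83.3% of the D.

Did the spring run allow time for the climb? The half-life of D under its first step at charged G was 0.660 min, and that of D.G under the next step, at the concentrations as charged, 0.26 min, both short against 15 min, so I expected the amounts to matter more than the clock in spring.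

Did Z then survive? I took the spare G, the charged c(G) less 3 times the charged c(D). In spring it came out at −0.0500 M, a shortfall, and G meets G.D.G with a constant 12.4 times that for Z, so I committed to Z as the spring leader, below its ceiling. At noon the spare was 0.450 M, and I treated the loss of Z as pseudo-first-order at that c(G), with a half-life of 1.51 min. The half-life count, the run time over that half-life, was 9.93, which by my estimate left Z 0.103% of what reached it, so I committed to G.Z at noon.

The forecast gave Z at 60% (52% to 67%) in spring and G.Z at 90% (84% to 95%) at noon, where “G stays in large excess”; its spring figure lies below my ceiling, which is a bound and no estimate.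

The simulation gave Z at 56.5% in spring and G.Z at 94.2% at noon. Spring ended with 0.57% of its G free and 20.2% of the D in D.G.Z. At noon Z fell from 6.19% at 7.50 min to 0.385% at 15.0 min, a reading of 4.01 half-lives where my count allots 4.96, with free G ending at 0.361 M, below the spare.

The neighbour of spring charged with 0.42 M of G has a spare of 0.120 M and a count of 2.65, which by the same estimate leaves Z 15.9% of what reached it, so I expected G.Z ahead there. Computed, G.Z led that neighbour at 63.5%, with Z at 24.9%.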